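**Retrosynthetic overview**

1. Target 51 is a 28-membered pentaene macrolactone. Its only ring is closed last, by an intramolecular Sm(II) pinacol (ketyl–carbonyl) coupling of seco-dialdehyde 49 that forms C13–C14 and sets both new carbinol centres; global desilylation follows.
2. Enabling feature: inside the lactone ring C13 and C14 are adjacent secondary carbinol carbons (the 1,2-diol of the C13–C15 triol, between C12H2 and the allylic C15–O stereocentre). Both are therefore aldehyde carbons of like polarity that a one-electron reductant can join. The C1–O–C27 ester is the tether and C15–OTBS the control element.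
3. 49 ⇐ seco ester 47 ⇐ Yamaguchi union of acid 28 (C1–C13, C1′–C6′) and alcohol 45 (C14–C27).
4. 28 ⇐ Evans syn-aldol (C2–C3) of imide 7 with aldehyde 23. 23 ⇐ statin building block 8 (C7–C13; supplies C9 and C11) by a 1,5-anti boron aldol (C5–C6) and a 1,3-anti reduction (C7).
5. 45 ⇐ two Suzuki couplings (C23–C24, C17–C18) of boronate 40 (Marshall propargylation), bromodienal 42 and Z-iodide 35 (anti-carbomagnesiation of a glyceraldehyde-derived alkyne). Ring order: the purchased dioxane and dioxolane rings are opened in steps 11 and 21; the macrocycle forms in step 35.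

Key step: step 35

Remarks (assumptions):
- The SMILES is read literally: C16=C17 has C15 and C18 on the same side (16Z, methyl trans to C18); the other four alkenes are E.
- Locants C1–C27 and C1′–C6′ are those of the target (C1 = lactone carbonyl, C27 = carbinol carbon of the lactone oxygen). A stereocentre quoted by target locant has the spatial arrangement it has in the target; the SMILES is authoritative.
- TBS = tert-butyldimethylsilyl, TES = triethylsilyl, Bn = benzyl, Bpin = 4,4,5,5-tetramethyl-1,3,2-dioxaborolan-2-yl. All polyene intermediates are handled in the dark under argon.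

**Part A – side-chain imide (C1, C2, C1′–C6′)**

Step 1
Reactants: 1 methyl 3-oxooctanoate
Product: 2 methyl (3S)-3-hydroxyoctanoate
Conditions: H2 (50 atm), RuCl2[(S)-BINAP] (0.2 mol%), MeOH, 50 °C
Reagents that add atoms: none
Why: Noyori asymmetric hydrogenation of a β-keto ester; the (S)-BINAP–Ru catalyst should deliver the (3S)-carbinol that becomes C1′.

Step 2
Reactants: 2 methyl (3S)-3-hydroxyoctanoate
Product: 3 methyl (3S)-3-(TBS-oxy)octanoate
Conditions: TBSCl, imidazole, DMF, rt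
Reagents that add atoms: tert-butyldimethylsilyl chloride CC(C)(C)[Si](C)(C)Cl
Why: Imidazole-promoted O-silylation protects the C1′ hydroxyl as a base-stable silyl ether.

Step 3
Reactants: 3 methyl (3S)-3-(TBS-oxy)octanoate
Product: 4 (3S)-3-(TBS-oxy)octanoic acid
Conditions: LiOH·H2O, THF/MeOH/H2O, 0 °C → rt; then 1 M HCl to pH 4
Reagents that add atoms: lithium hydroxide [Li+].[OH-]
Why: Ester saponification at low temperature, where E1cB loss of the β-silyloxy group should not compete and the stereocentre is untouched.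

Step 4
Reactants: 4 (3S)-3-(TBS-oxy)octanoic acid, 5 (4R)-4-benzyl-1,3-oxazolidin-2-one
Product: 7 (4R)-4-benzyl-3-[(3S)-3-(TBS-oxy)octanoyl]-1,3-oxazolidin-2-one, via mixed pivalic anhydride 6 (not isolated)
Conditions: PivCl, Et3N, THF, −20 °C; then 5, LiCl, rt
Reagents that add atoms: pivaloyl chloride CC(C)(C)C(=O)Cl (in intermediate 6 only)
Why: N-Acylation of the oxazolidinone through the mixed anhydride (Evans auxiliary attachment, LiCl/Et3N variant) does not touch the β-stereocentre.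

**Part B – acid 28 (C1–C13)**

Step 5
Reactants: 8 tert-butyl 2-[(4R,6R)-6-(cyanomethyl)-2,2-dimethyl-1,3-dioxan-4-yl]acetate
Product: 9 2-[(4R,6S)-6-(2-hydroxyethyl)-2,2-dimethyl-1,3-dioxan-4-yl]acetonitrile
Conditions: LiBH4, MeOH (1 equiv), THF, 0 → 45 °C
Reagents that add atoms: none
Why: Chemoselective borohydride reduction: LiBH4 reduces the ester (C7) but neither the nitrile (C13) nor the ketal, so the two ends of the pseudo-symmetric C7–C13 unit stay differentiated.

Step 6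
Reactants: 9 2-[(4R,6S)-6-(2-hydroxyethyl)-2,2-dimethyl-1,3-dioxan-4-yl]acetonitrile
Product: 10 2-[(4R,6R)-2,2-dimethyl-6-(2-oxoethyl)-1,3-dioxan-4-yl]acetonitrile
Conditions: Dess–Martin periodinane, NaHCO3, CH2Cl2, 0 °C → rt
Reagents that add atoms: none
Why: Dess–Martin oxidation of the primary alcohol under buffered, non-enolising conditions that should not eliminate the β-alkoxy aldehyde.

Step 7
Reactants: 10 2-[(4R,6R)-2,2-dimethyl-6-(2-oxoethyl)-1,3-dioxan-4-yl]acetonitrile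
Product: 11 2-[(4R,6S)-6-(2-hydroxypropyl)-2,2-dimethyl-1,3-dioxan-4-yl]acetonitrile (both carbinol epimers)
Conditions: MeMgBr, THF, −78 °C; aq. NH4Cl
Reagents that add atoms: methylmagnesium bromide C[Mg]Br
Why: Grignard addition to the aldehyde at −78 °C, where the nitrile is inert; the new carbinol centre is erased in step 8, so its configuration does not matter.

Step 8
Reactants: 11 2-[(4R,6S)-6-(2-hydroxypropyl)-2,2-dimethyl-1,3-dioxan-4-yl]acetonitrile
Product: 12 2-[(4R,6R)-2,2-dimethyl-6-(2-oxopropyl)-1,3-dioxan-4-yl]acetonitrile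
Conditions: Dess–Martin periodinane, NaHCO3, CH2Cl2, rt
Reagents that add atoms: none
Why: Dess–Martin oxidation gives the methyl ketone (C6–C7) that carries a β-oxygen at C9 for the next step.

Step 9
Reactants: 12 2-[(4R,6R)-2,2-dimethyl-6-(2-oxopropyl)-1,3-dioxan-4-yl]acetonitrile, 13 3-(benzyloxy)propanal
Product: 15 C3–C13 aldol adduct (C3-OBn; C5-OH; C7 ketone; C9/C11 acetonide; C13 nitrile), via dicyclohexylboron enolate 14 (not isolated)
Conditions: (c-Hex)2BCl, Et3N, Et2O, −78 → 0 °C; then 13, −78 → −20 °C; MeOH, pH 7 buffer, 30% H2O2, 0 °C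
Reagents that add atoms: chlorodicyclohexylborane ClB(C1CCCCC1)C1CCCCC1 (in intermediate 14 only)
Why: Paterson/Evans boron aldol reaction of a β-alkoxy methyl ketone; the kinetic methyl-side enolate should add with 1,5-anti induction from the C9 ketal oxygen (formyl C–H···O contact in the boat transition state) and so set C5.

Step 10
Reactants: 15 C3–C13 aldol adduct
Product: 16 C3–C13 5,7-anti-diol (C3-OBn; C9/C11 acetonide; C13 nitrile)
Conditions: Me4NBH(OAc)3, MeCN/AcOH 1:1, −30 °C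
Reagents that add atoms: none
Why: Evans–Saksena reduction; the C5-O-bound acetoxyborohydride delivers hydride intramolecularly through a chair transition state, which should give the 1,3-anti diol and set C7.

Step 11
Reactants: 16 C3–C13 5,7-anti-diol
Product: 17 C3–C13 5,7,9,11-tetraol (C3-OBn; C13 nitrile)
Conditions: CSA (10 mol%), MeOH, rt
Reagents that add atoms: none
Why: Acid-catalysed transketalisation removes the acetonide early, so that no acid-labile ketal has to be cleaved once the pentaene and its allylic C15 oxygen are present.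

Step 12
Reactants: 17 C3–C13 5,7,9,11-tetraol
Product: 18 5,7,9,11-tetrakis-O-TBS nitrile (C3-OBn)
Conditions: TBSOTf, 2,6-lutidine, CH2Cl2, −78 → 0 °C
Reagents that add atoms: tert-butyldimethylsilyl triflate CC(C)(C)[Si](C)(C)OS(=O)(=O)C(F)(F)F
Why: Exhaustive silylation with the silyl triflate protects the four secondary hydroxyls as TBS ethers, the only protecting group left for the end of the route.

Step 13
Reactants: 18 5,7,9,11-tetrakis-O-TBS nitrile
Product: 20 C13 primary alcohol (C3-OBn; 5,7,9,11-tetrakis-O-TBS), via C13 aldehyde 19 (not isolated)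
Conditions: DIBAL-H, CH2Cl2, −78 °C; aq. Rochelle salt; crude 19: NaBH4, MeOH, 0 °C
Reagents that add atoms: water O
Why: DIBAL-H stops at the N-aluminio aldimine, whose hydrolysis gives the aldehyde, and borohydride reduction then gives the C13 alcohol.

Step 14
Reactants: 20 C13 primary alcohol
Product: 21 C13-O-TES ether (C3-OBn; 5,7,9,11-tetrakis-O-TBS)
Conditions: TESCl, imidazole, CH2Cl2, 0 °C
Reagents that add atoms: triethylsilyl chloride CC[Si](CC)(CC)Cl
Why: Silylation gives a primary TES ether that can later be removed in the presence of secondary TBS ethers.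

Step 15
Reactants: 21 C13-O-TES ether
Product: 22 C3 primary alcohol (5,7,9,11-tetrakis-O-TBS; C13-O-TES)
Conditions: H2 (1 atm), Pd(OH)2/C, NaHCO3 (trace), EtOAc, rt
Reagents that add atoms: none
Why: Neutral hydrogenolysis of the benzyl ether; the substrate has no alkene and silyl ethers are stable to it.

Step 16
Reactants: 22 C3 primary alcohol
Product: 23 C3 aldehyde (C3–C13 fragment; 5,7,9,11-tetrakis-O-TBS; C13-O-TES)
Conditions: Dess–Martin periodinane, NaHCO3, CH2Cl2, 0 °C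
Reagents that add atoms: none
Why: Buffered Dess–Martin oxidation gives the β-silyloxy aldehyde without elimination.

Step 17
Reactants: 7 (4R)-4-benzyl-3-[(3S)-3-(TBS-oxy)octanoyl]-1,3-oxazolidin-2-one, 23 C3 aldehyde
Product: 25 Evans aldol adduct (N-acyl oxazolidinone of the C1–C13 chain; C3-OH; C1′-O-TBS), via Z-dibutylboron enolate 24 (not isolated)
Conditions: 7, Bu2BOTf, i-Pr2NEt, CH2Cl2, −78 → 0 °C; then 23, −78 → 0 °C; MeOH, pH 7 buffer, 30% H2O2, 0 °C
Reagents that add atoms: dibutylboron triflate CCCCB(CCCC)OS(=O)(=O)C(F)(F)F (in intermediate 24 only)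
Why: Evans syn-aldol reaction; the Z-boron enolate reacts through a Zimmerman–Traxler chair with the face dictated by the (R)-benzyl auxiliary, which should set C2 (S) and C3 (S) syn, the C1′ and C5 centres being spectators.

Step 18
Reactants: 25 Evans aldol adduct
Product: 26 C3-O-TBS imide
Conditions: TBSOTf, 2,6-lutidine, CH2Cl2, −78 → 0 °C
Reagents that add atoms: tert-butyldimethylsilyl triflate CC(C)(C)[Si](C)(C)OS(=O)(=O)C(F)(F)F
Why: Silylation of the aldol hydroxyl blocks retro-aldol cleavage and completes the all-silyl protection.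

Step 19
Reactants: 26 C3-O-TBS imide
Product: 28 acid (C1–C13; hexakis-O-TBS at C1′/C3/C5/C7/C9/C11; C13-O-TES), via peroxy acid 27 (not isolated)
Conditions: LiOH, 30% H2O2, THF/H2O 3:1, 0 °C; aq. Na2SO3; NaHSO4 to pH 4
Reagents that add atoms: hydrogen peroxide OO
Why: Hydroperoxide attacks the exocyclic imide carbonyl selectively even in hindered cases (Evans auxiliary cleavage), and the weakly basic conditions should not epimerise C2.

**Part C – Z-iodide 35 (C14–C17)**

Step 20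
Reactants: 29 (R)-2,2-dimethyl-1,3-dioxolane-4-carbaldehyde
Product: 30 (4S)-4-ethynyl-2,2-dimethyl-1,3-dioxolane
Conditions: dimethyl (1-diazo-2-oxopropyl)phosphonate, K2CO3, MeOH, 0 °C → rt
Reagents that add atoms: dimethyl (1-diazo-2-oxopropyl)phosphonate COP(=O)(OC)C(=[N+]=[N-])C(C)=O
Why: Ohira–Bestmann (Seyferth–Gilbert) homologation turns the aldehyde into the terminal alkyne under mild carbonate conditions that should keep the α-stereocentre (future C15).

Step 21
Reactants: 30 (4S)-4-ethynyl-2,2-dimethyl-1,3-dioxolane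
Product: 31 (2S)-but-3-yne-1,2-diol
Conditions: Dowex 50WX8 (H+), MeOH, rt
Reagents that add atoms: none
Why: Acid-resin transketalisation frees the diol needed to direct the next step, with a filtration-only work-up for a water-soluble product.

Step 22
Reactants: 31 (2S)-but-3-yne-1,2-diol
Product: 33 (2S,3Z)-4-iodo-3-methylbut-3-ene-1,2-diol, via chelated alkenylmagnesium species 32 (not isolated)
Conditions: MeMgBr (5 equiv), CuI (0.2 equiv), THF, −20 °C → rt; then I2, THF, −78 → 0 °C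
Reagents that add atoms: methylmagnesium bromide C[Mg]Br; iodine II
Why: Copper-catalysed anti-carbomagnesiation of a propargylic alkoxide (Duboudin–Jousseaume) puts the methyl on C16 and magnesium on C17 cis to the carbinol in a five-membered chelate, and iodinolysis with retention should give the Z-iodide.

Step 23
Reactants: 33 (2S,3Z)-4-iodo-3-methylbut-3-ene-1,2-diol
Product: 34 (2S,3Z)-4-iodo-3-methyl-1-(TES-oxy)but-3-en-2-ol
Conditions: TESCl (1.05 equiv), imidazole, CH2Cl2, −78 → −30 °C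
Reagents that add atoms: triethylsilyl chloride CC[Si](CC)(CC)Cl
Why: Kinetic silylation of the primary (C14) hydroxyl over the hindered secondary allylic one.

Step 24
Reactants: 34 (2S,3Z)-4-iodo-3-methyl-1-(TES-oxy)but-3-en-2-ol
Product: 35 (2S,3Z)-2-(TBS-oxy)-4-iodo-3-methyl-1-(TES-oxy)but-3-ene
Conditions: TBSOTf, 2,6-lutidine, CH2Cl2, −78 °C
Reagents that add atoms: tert-butyldimethylsilyl triflate CC(C)(C)[Si](C)(C)OS(=O)(=O)C(F)(F)F
Why: Silylation gives the bulky, non-chelating C15 TBS ether that later steers the key step.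

**Part D – alcohol 45 (C14–C27)**

Step 25
Reactants: 36 (R)-but-3-yn-2-ol
Product: 37 (R)-but-3-yn-2-yl methanesulfonate
Conditions: MsCl, Et3N, CH2Cl2, −78 → 0 °C
Reagents that add atoms: methanesulfonyl chloride CS(=O)(=O)Cl
Why: O-Sulfonylation with retention gives the propargylic electrophile for the Marshall reaction.

Step 26
Reactants: 37 (R)-but-3-yn-2-yl methanesulfonate, 38 acetaldehyde
Product: 39 (2R,3S)-3-methylpent-4-yn-2-ol
Conditions: Pd(OAc)2 (5 mol%), PPh3 (5 mol%), Et2Zn (3 equiv), THF, −78 → −20 °C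
Reagents that add atoms: none
Why: Marshall propargylation; anti-SN2′ palladation, transmetalation to a configurationally defined allenylzinc and cyclic SE2′ addition to the aldehyde should give the anti homopropargylic alcohol, with C26 set by the mesylate and C27 by the chair transition state.

Step 27
Reactants: 39 (2R,3S)-3-methylpent-4-yn-2-ol
Product: 40 (2R,3S,4E)-3-methyl-5-(Bpin)pent-4-en-2-ol
Conditions: pinacolborane (2.2 equiv), Cp2Zr(H)Cl (10 mol%), Et3N (10 mol%), CH2Cl2, rt; MeOH work-up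
Reagents that add atoms: pinacolborane [H]B1OC(C)(C)C(C)(C)O1
Why: Zirconium-catalysed syn-hydroboration of the terminal alkyne gives the E-alkenylboronate (C24=C25); the O-boryl group formed at the free hydroxyl is cleaved on work-up.

Step 28
Reactants: 41 glutaconaldehyde potassium salt
Product: 42 (2E,4E)-5-bromopenta-2,4-dienal
Conditions: PPh3, Br2, CH2Cl2, 0 °C; then 41, 0 °C → rt
Reagents that add atoms: bromine BrBr
Why: Deoxybromination of the dienolate by dibromotriphenylphosphorane (addition–elimination at the vinylogous acyl position) gives the thermodynamically preferred all-E bromodienal.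

Step 29
Reactants: 40 (2R,3S,4E)-3-methyl-5-(Bpin)pent-4-en-2-ol, 42 (2E,4E)-5-bromopenta-2,4-dienal
Product: 43 (2E,4E,6E,8S,9R)-9-hydroxy-8-methyldeca-2,4,6-trienal
Conditions: Pd(PPh3)4 (5 mol%), aq. K3PO4, THF, rt
Reagents that add atoms: none
Why: Suzuki–Miyaura coupling with retention of both alkene geometries forms C23–C24; the free hydroxyl and the aldehyde are tolerated.

Step 30
Reactants: 43 (2E,4E,6E,8S,9R)-9-hydroxy-8-methyldeca-2,4,6-trienal
Product: 44 (2R,3S,4E,6E,8E,10E)-3-methyl-11-(Bpin)undeca-4,6,8,10-tetraen-2-ol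
Conditions: CrCl2 (8 equiv), LiI (4 equiv), Cl2CHBpin (2 equiv), THF, rt
Reagents that add atoms: 2-(dichloromethyl)-4,4,5,5-tetramethyl-1,3,2-dioxaborolane ClC(Cl)B1OC(C)(C)C(C)(C)O1
Why: Takai–Utimoto boryl olefination; the gem-dichromium reagent adds to the aldehyde and eliminates anti-periplanar to give the E-alkenylboronate (C18=C19).

Step 31
Reactants: 35 (2S,3Z)-2-(TBS-oxy)-4-iodo-3-methyl-1-(TES-oxy)but-3-ene, 44 (2R,3S,4E,6E,8E,10E)-3-methyl-11-(Bpin)undeca-4,6,8,10-tetraen-2-ol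
Product: 45 C14–C27 pentaenyl alcohol (16Z,18E,20E,22E,24E; C14-O-TES; C15-O-TBS; free C27-OH)
Conditions: Pd(PPh3)4 (10 mol%), TlOEt, THF/H2O 3:1, rt
Reagents that add atoms: none
Why: Thallium-accelerated Suzuki–Miyaura coupling at room temperature forms C17–C18 with retention at both partners and so completes the pentaene with the Z-trisubstituted terminus.

**Part E – union, key step, deprotection**

Step 32
Reactants: 28 acid (C1–C13), 45 C14–C27 pentaenyl alcohol
Product: 47 seco ester (C1–O–C27 ester; C13-O-TES; C14-O-TES; heptakis-O-TBS), via mixed trichlorobenzoic anhydride 46 (not isolated)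
Conditions: 2,4,6-trichlorobenzoyl chloride, Et3N, THF, rt; then 45, DMAP, toluene, rt
Reagents that add atoms: 2,4,6-trichlorobenzoyl chloride O=C(Cl)c1c(Cl)cc(Cl)cc1Cl (in intermediate 46 only)
Why: Yamaguchi esterification; DMAP-mediated acyl transfer from the mixed anhydride to the only free hydroxyl (C27) under conditions that should keep the C2 configuration.

Step 33
Reactants: 47 seco ester
Product: 48 seco diol (C13-OH; C14-OH; heptakis-O-TBS)
Conditions: PPTS (0.2 equiv), MeOH/CH2Cl2 1:4, 0 °C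
Reagents that add atoms: none
Why: Selective solvolysis; primary TES ethers are cleaved far faster than secondary TBS ethers under mild acid, and the pentaene and the silylated C15 oxygen should survive PPTS at 0 °C.

Step 34
Reactants: 48 seco diol
Product: 49 seco dialdehyde (C13 and C14 aldehydes; heptakis-O-TBS)
Conditions: Dess–Martin periodinane (3 equiv), NaHCO3, CH2Cl2, 0 °C; crude product used at once
Reagents that add atoms: none
Why: Double Dess–Martin oxidation under buffered, non-basic conditions; the α-silyloxy C14 aldehyde should keep its C15 configuration because A(1,3) strain of the Z-alkene holds C15–H in the alkene plane, away from overlap with the polyene π system.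

Step 35
Reactants: 49 seco dialdehyde
Product: 50 heptakis-O-TBS macrolactone with free (13S,14R)-13,14-diol
Conditions: SmI2 (6 equiv, 0.1 M in THF), THF, 0 °C → rt, syringe-pump addition of 49 over 10 h (final 1 mM), no HMPA, no proton source, Ar, dark; then sat. aq. NaHCO3/Na2S2O3
Reagents that add atoms: none
Why: Inner-sphere electron transfer from Sm(II) to the more electron-poor, α-silyloxy C14 aldehyde gives a Sm(III) ketyl that captures the Sm-bound C13 aldehyde (or its ketyl) in an O–Sm–O bridged array, and C13–C14 bond formation with a second electron transfer gives the samarium 13,14-diolate, released as the diol on work-up. The closest known reactions are the pinacol (reductive carbonyl coupling) macrocyclisations of ω-dialdehydes with SmI2 or low-valent titanium and the SmI2 pinacol cyclisations of α-alkoxy dialdehydes. The one ring formed, the 28-membered lactone, closes end to end in a formal 28-exo-trig attack of the ketyl carbon on the second C=O, favoured over oligomerisation by pseudo-dilution and by the rigid pentaene and s-trans ester, which remove rotors from the tether. C14 is controlled by C15: the bulky, non-chelating OTBS lies anti to the forming bond (polar Felkin–Anh/Cornforth) and the partner passes C15–H, which gives 14,15-anti; C13 is controlled by the bridged transition state, in which the two Sm-bound oxygens are gauche and the two chain termini anti, which gives the 13,14-syn (threo) diol, with C11–OTBS a weak β-spectator. The step needs chemoselectivity for the two aldehydes (SmI2 in THF without HMPA should leave the hindered ester and the unactivated pentaene alone), no β-elimination of the C15 oxygen (without a proton source the ketyl is not reduced further before it couples), and Felkin/threo selectivity, which the α-OTBS group and the metal bridge should secure.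

Step 36
Reactants: 50 heptakis-O-TBS macrolactone
Product: 51 target (CNP0269947.1)
Conditions: HF·pyridine, pyridine, THF, 0 °C → rt, polypropylene vessel, dark
Reagents that add atoms: none
Why: Global fluoride desilylation under pyridine-buffered conditions removes the seven TBS ethers without strong acid or base, which should spare the lactone (β-hydroxy ester, retro-aldol prone) and the allylic C15 carbinol of the pentaene.

**Compound list**

1 | methyl 3-oxooctanoate | CCCCCC(=O)CC(=O)OC | starting material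
2 | methyl (3S)-3-hydroxyoctanoate | CCCCC[C@H](O)CC(=O)OC | intermediate
3 | methyl (3S)-3-(TBS-oxy)octanoate | CCCCC[C@H](O[Si](C)(C)C(C)(C)C)CC(=O)OC | intermediate
4 | (3S)-3-(TBS-oxy)octanoic acid | CCCCC[C@H](O[Si](C)(C)C(C)(C)C)CC(=O)O | intermediate
5 | (4R)-4-benzyl-1,3-oxazolidin-2-one | O=C1N[C@H](Cc2ccccc2)CO1 | starting material
6 | mixed pivalic anhydride of 4 (not isolated) | CCCCC[C@H](O[Si](C)(C)C(C)(C)C)CC(=O)OC(=O)C(C)(C)C | intermediate
7 | (4R)-4-benzyl-3-[(3S)-3-(TBS-oxy)octanoyl]-1,3-oxazolidin-2-one | CCCCC[C@H](O[Si](C)(C)C(C)(C)C)CC(=O)N1[C@H](Cc2ccccc2)COC1=O | intermediate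
8 | tert-butyl 2-[(4R,6R)-6-(cyanomethyl)-2,2-dimethyl-1,3-dioxan-4-yl]acetate (C7–C13; C9/C11 syn-acetonide) | CC(C)(C)OC(=O)C[C@H]1C[C@@H](CC#N)OC(C)(C)O1 | starting material
9 | 2-[(4R,6S)-6-(2-hydroxyethyl)-2,2-dimethyl-1,3-dioxan-4-yl]acetonitrile | OCC[C@H]1C[C@@H](CC#N)OC(C)(C)O1 | intermediate
10 | 2-[(4R,6R)-2,2-dimethyl-6-(2-oxoethyl)-1,3-dioxan-4-yl]acetonitrile | O=CC[C@H]1C[C@@H](CC#N)OC(C)(C)O1 | intermediate
11 | 2-[(4R,6S)-6-(2-hydroxypropyl)-2,2-dimethyl-1,3-dioxan-4-yl]acetonitrile (carbinol epimers) | CC(O)C[C@H]1C[C@@H](CC#N)OC(C)(C)O1 | intermediate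
12 | 2-[(4R,6R)-2,2-dimethyl-6-(2-oxopropyl)-1,3-dioxan-4-yl]acetonitrile (C6–C13 methyl ketone) | CC(=O)C[C@H]1C[C@@H](CC#N)OC(C)(C)O1 | intermediate
13 | 3-(benzyloxy)propanal | O=CCCOCc1ccccc1 | starting material
14 | dicyclohexylboron enolate of 12 (not isolated) | C=C(OB(C1CCCCC1)C1CCCCC1)C[C@H]1C[C@@H](CC#N)OC(C)(C)O1 | intermediate
15 | C3–C13 aldol adduct: C3-OBn, C5-OH (as in target), C7 ketone, C9/C11 acetonide, C13 nitrile | c1ccccc1COCC[C@@H](O)CC(=O)C[C@H]1C[C@@H](CC#N)OC(C)(C)O1 | intermediate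
16 | C3–C13 5,7-anti-diol: C5 and C7 as in target, C9/C11 acetonide, C13 nitrile | c1ccccc1COCC[C@@H](O)C[C@H](O)C[C@H]1C[C@@H](CC#N)OC(C)(C)O1 | intermediate
17 | C3–C13 5,7,9,11-tetraol nitrile (C3-OBn; all four centres as in target) | c1ccccc1COCC[C@@H](O)C[C@H](O)C[C@H](O)C[C@H](O)CC#N | intermediate
18 | 5,7,9,11-tetrakis-O-TBS nitrile (C3-OBn) | c1ccccc1COCC[C@@H](O[Si](C)(C)C(C)(C)C)C[C@H](O[Si](C)(C)C(C)(C)C)C[C@H](O[Si](C)(C)C(C)(C)C)C[C@H](O[Si](C)(C)C(C)(C)C)CC#N | intermediate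
19 | C13 aldehyde of 18 (not isolated) | c1ccccc1COCC[C@@H](O[Si](C)(C)C(C)(C)C)C[C@H](O[Si](C)(C)C(C)(C)C)C[C@H](O[Si](C)(C)C(C)(C)C)C[C@H](O[Si](C)(C)C(C)(C)C)CC=O | intermediate
20 | C13 primary alcohol (C3-OBn; tetrakis-O-TBS) | c1ccccc1COCC[C@@H](O[Si](C)(C)C(C)(C)C)C[C@H](O[Si](C)(C)C(C)(C)C)C[C@H](O[Si](C)(C)C(C)(C)C)C[C@H](O[Si](C)(C)C(C)(C)C)CCO | intermediate
21 | C13-O-TES ether (C3-OBn; tetrakis-O-TBS) | c1ccccc1COCC[C@@H](O[Si](C)(C)C(C)(C)C)C[C@H](O[Si](C)(C)C(C)(C)C)C[C@H](O[Si](C)(C)C(C)(C)C)C[C@H](O[Si](C)(C)C(C)(C)C)CCO[Si](CC)(CC)CC | intermediate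
22 | C3 primary alcohol (tetrakis-O-TBS; C13-O-TES) | OCC[C@@H](O[Si](C)(C)C(C)(C)C)C[C@H](O[Si](C)(C)C(C)(C)C)C[C@H](O[Si](C)(C)C(C)(C)C)C[C@H](O[Si](C)(C)C(C)(C)C)CCO[Si](CC)(CC)CC | intermediate
23 | C3 aldehyde, C3–C13 fragment (tetrakis-O-TBS; C13-O-TES) | O=CC[C@@H](O[Si](C)(C)C(C)(C)C)C[C@H](O[Si](C)(C)C(C)(C)C)C[C@H](O[Si](C)(C)C(C)(C)C)C[C@H](O[Si](C)(C)C(C)(C)C)CCO[Si](CC)(CC)CC | intermediate
24 | Z-dibutylboron enolate of 7 (not isolated) | CCCCC[C@H](O[Si](C)(C)C(C)(C)C)/C=C(\OB(CCCC)CCCC)N1[C@H](Cc2ccccc2)COC1=O | intermediate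
25 | Evans aldol adduct: imide of the C1–C13 chain, C2 and C3 as in target, free C3-OH | CCCCC[C@H](O[Si](C)(C)C(C)(C)C)[C@@H](C(=O)N1[C@H](Cc2ccccc2)COC1=O)[C@@H](O)C[C@@H](O[Si](C)(C)C(C)(C)C)C[C@H](O[Si](C)(C)C(C)(C)C)C[C@H](O[Si](C)(C)C(C)(C)C)C[C@H](O[Si](C)(C)C(C)(C)C)CCO[Si](CC)(CC)CC | intermediate
26 | C3-O-TBS imide | CCCCC[C@H](O[Si](C)(C)C(C)(C)C)[C@@H](C(=O)N1[C@H](Cc2ccccc2)COC1=O)[C@@H](O[Si](C)(C)C(C)(C)C)C[C@@H](O[Si](C)(C)C(C)(C)C)C[C@H](O[Si](C)(C)C(C)(C)C)C[C@H](O[Si](C)(C)C(C)(C)C)C[C@H](O[Si](C)(C)C(C)(C)C)CCO[Si](CC)(CC)CC | intermediate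
27 | peroxy acid of 28 (not isolated) | CCCCC[C@H](O[Si](C)(C)C(C)(C)C)[C@@H](C(=O)OO)[C@@H](O[Si](C)(C)C(C)(C)C)C[C@@H](O[Si](C)(C)C(C)(C)C)C[C@H](O[Si](C)(C)C(C)(C)C)C[C@H](O[Si](C)(C)C(C)(C)C)C[C@H](O[Si](C)(C)C(C)(C)C)CCO[Si](CC)(CC)CC | intermediate
28 | acid, C1–C13 fragment with C1′–C6′ side chain (hexakis-O-TBS; C13-O-TES; all centres as in target) | CCCCC[C@H](O[Si](C)(C)C(C)(C)C)[C@@H](C(=O)O)[C@@H](O[Si](C)(C)C(C)(C)C)C[C@@H](O[Si](C)(C)C(C)(C)C)C[C@H](O[Si](C)(C)C(C)(C)C)C[C@H](O[Si](C)(C)C(C)(C)C)C[C@H](O[Si](C)(C)C(C)(C)C)CCO[Si](CC)(CC)CC | intermediate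
29 | (R)-2,2-dimethyl-1,3-dioxolane-4-carbaldehyde | O=C[C@H]1COC(C)(C)O1 | starting material
30 | (4S)-4-ethynyl-2,2-dimethyl-1,3-dioxolane | C#C[C@H]1COC(C)(C)O1 | intermediate
31 | (2S)-but-3-yne-1,2-diol | C#C[C@H](O)CO | intermediate
32 | chelated (Z)-alkenylmagnesium bis-alkoxide (not isolated) | Br[Mg]/C=C(/C)[C@H](O[Mg]Br)CO[Mg]Br | intermediate
33 | (2S,3Z)-4-iodo-3-methylbut-3-ene-1,2-diol | I/C=C(/C)[C@H](O)CO | intermediate
34 | (2S,3Z)-4-iodo-3-methyl-1-(TES-oxy)but-3-en-2-ol | I/C=C(/C)[C@H](O)CO[Si](CC)(CC)CC | intermediate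
35 | (2S,3Z)-2-(TBS-oxy)-4-iodo-3-methyl-1-(TES-oxy)but-3-ene (C14–C17) | I/C=C(/C)[C@H](O[Si](C)(C)C(C)(C)C)CO[Si](CC)(CC)CC | intermediate
36 | (R)-but-3-yn-2-ol | C[C@@H](O)C#C | starting material
37 | (R)-but-3-yn-2-yl methanesulfonate | C[C@@H](OS(C)(=O)=O)C#C | intermediate
38 | acetaldehyde | CC=O | starting material
39 | (2R,3S)-3-methylpent-4-yn-2-ol | O[C@H](C)[C@@H](C)C#C | intermediate
40 | (2R,3S,4E)-3-methyl-5-(Bpin)pent-4-en-2-ol | O[C@H](C)[C@@H](C)/C=C/B1OC(C)(C)C(C)(C)O1 | intermediate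
41 | glutaconaldehyde potassium salt | [K+].[O-]/C=C/C=C/C=O | starting material
42 | (2E,4E)-5-bromopenta-2,4-dienal | O=C/C=C/C=C/Br | intermediate
43 | (2E,4E,6E,8S,9R)-9-hydroxy-8-methyldeca-2,4,6-trienal | O[C@H](C)[C@@H](C)/C=C/C=C/C=C/C=O | intermediate
44 | (2R,3S,4E,6E,8E,10E)-3-methyl-11-(Bpin)undeca-4,6,8,10-tetraen-2-ol | O[C@H](C)[C@@H](C)/C=C/C=C/C=C/C=C/B1OC(C)(C)C(C)(C)O1 | intermediate
45 | C14–C27 pentaenyl alcohol (16Z,18E,20E,22E,24E; C14-O-TES; C15-O-TBS; C15, C26, C27 as in target) | O[C@H](C)[C@@H](C)/C=C/C=C/C=C/C=C/C=C(/C)[C@H](O[Si](C)(C)C(C)(C)C)CO[Si](CC)(CC)CC | intermediate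
46 | mixed 2,4,6-trichlorobenzoic anhydride of 28 (not isolated) | CCCCC[C@H](O[Si](C)(C)C(C)(C)C)[C@@H](C(=O)OC(=O)c1c(Cl)cc(Cl)cc1Cl)[C@@H](O[Si](C)(C)C(C)(C)C)C[C@@H](O[Si](C)(C)C(C)(C)C)C[C@H](O[Si](C)(C)C(C)(C)C)C[C@H](O[Si](C)(C)C(C)(C)C)C[C@H](O[Si](C)(C)C(C)(C)C)CCO[Si](CC)(CC)CC | intermediate
47 | seco ester (C1–O–C27; C13-O-TES; C14-O-TES; heptakis-O-TBS) | CCCCC[C@H](O[Si](C)(C)C(C)(C)C)[C@@H](C(=O)O[C@H](C)[C@@H](C)/C=C/C=C/C=C/C=C/C=C(/C)[C@H](O[Si](C)(C)C(C)(C)C)CO[Si](CC)(CC)CC)[C@@H](O[Si](C)(C)C(C)(C)C)C[C@@H](O[Si](C)(C)C(C)(C)C)C[C@H](O[Si](C)(C)C(C)(C)C)C[C@H](O[Si](C)(C)C(C)(C)C)C[C@H](O[Si](C)(C)C(C)(C)C)CCO[Si](CC)(CC)CC | intermediate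
48 | seco diol (C13-OH; C14-OH; heptakis-O-TBS) | CCCCC[C@H](O[Si](C)(C)C(C)(C)C)[C@@H](C(=O)O[C@H](C)[C@@H](C)/C=C/C=C/C=C/C=C/C=C(/C)[C@H](O[Si](C)(C)C(C)(C)C)CO)[C@@H](O[Si](C)(C)C(C)(C)C)C[C@@H](O[Si](C)(C)C(C)(C)C)C[C@H](O[Si](C)(C)C(C)(C)C)C[C@H](O[Si](C)(C)C(C)(C)C)C[C@H](O[Si](C)(C)C(C)(C)C)CCO | intermediate
49 | seco dialdehyde (C13 and C14 aldehydes; heptakis-O-TBS) | CCCCC[C@H](O[Si](C)(C)C(C)(C)C)[C@@H](C(=O)O[C@H](C)[C@@H](C)/C=C/C=C/C=C/C=C/C=C(/C)[C@H](O[Si](C)(C)C(C)(C)C)C=O)[C@@H](O[Si](C)(C)C(C)(C)C)C[C@@H](O[Si](C)(C)C(C)(C)C)C[C@H](O[Si](C)(C)C(C)(C)C)C[C@H](O[Si](C)(C)C(C)(C)C)C[C@H](O[Si](C)(C)C(C)(C)C)CC=O | intermediate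
50 | heptakis-O-TBS macrolactone (TBS at O1′, O3, O5, O7, O9, O11, O15; free 13,14-diol; all centres as in target) | CCCCC[C@H](O[Si](C)(C)C(C)(C)C)[C@H]1C(=O)O[C@H](C)[C@@H](C)/C=C/C=C/C=C/C=C/C=C(/C)[C@H](O[Si](C)(C)C(C)(C)C)[C@H](O)[C@@H](O)C[C@@H](O[Si](C)(C)C(C)(C)C)C[C@@H](O[Si](C)(C)C(C)(C)C)C[C@@H](O[Si](C)(C)C(C)(C)C)C[C@H](O[Si](C)(C)C(C)(C)C)C[C@@H]1O[Si](C)(C)C(C)(C)C | intermediate
51 | CNP0269947.1 (28-membered pentaene macrolactone nonaol) | CCCCC[C@H](O)[C@H]1C(=O)O[C@H](C)[C@@H](C)/C=C/C=C/C=C/C=C/C=C(/C)[C@H](O)[C@H](O)[C@@H](O)C[C@@H](O)C[C@@H](O)C[C@@H](O)C[C@H](O)C[C@@H]1O | target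

**Totals and risks**

Total step count: 36. Longest linear sequence: 20 steps (8 → 51: steps 5–19 and 32–36).

Most likely to fail:

1. Step 35 (macrocyclic pinacol). The process at risk is weak discrimination between the two faces of C13 in the C–C bond-forming event (threo versus erythro), so that the 13-epimer forms, even if Felkin control at C14 holds. Fallback: separate the C13 stereocentre from the ring closure. It sets out from 49, which is cyclised as in step 35 without regard to C13 to the 13-epimeric macrocyclic diol F1. The less hindered C13 hydroxyl is silylated selectively (TESOTf, 2,6-lutidine, −78 °C) to the 13-O-TES ether F2, and the C14 hydroxyl is then silylated (TBSOTf, 2,6-lutidine) to the fully silylated compound F3. PPTS in MeOH/CH2Cl2 frees C13-OH again, giving the 13-epi alcohol F4, and Dess–Martin oxidation gives the macrocyclic 13-ketone F5. L-Selectride in THF at −78 °C should add anti to the perpendicular α-OTBS group at C14 (Felkin–Anh), giving the (13S)-alcohol F6 with the 13,14-syn relationship. F6 returns to the route at 51 under the conditions of step 36.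

2. Step 32 (esterification). The process at risk is slow acyl transfer from the α-branched mixed anhydride to the hindered C27 carbinol, so that C2 epimerisation through a ketene, β-elimination at C3 or decay of the light-sensitive pentaene alcohol competes. Fallback: change the order of fragment union. It sets out from 28 and 40. The small, polyene-free alcohol 40 can be used in excess and under forcing Yamaguchi or MNBA conditions (40–60 °C), and is acylated to the alkenylboronate ester F7. Suzuki coupling of F7 with 42 (as in step 29) gives the trienal ester F8. Takai–Utimoto boryl olefination (as in step 30) gives the tetraenylboronate ester F9. Suzuki coupling of F9 with 35 (as in step 31) returns to the route at 47.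

3. Step 26 (Marshall propargylation with acetaldehyde). The process at risk is loss of configurational purity of the allenylzinc before addition, together with poor mass balance from the volatile aldehyde and product. Fallback: crotylboration and cross-metathesis instead of propargylation and hydroboration. It sets out from 38, which is treated with Brown's (E)-crotyldiisopinocampheylborane [from trans-2-butene, n-BuLi/KOt-Bu, (−)-Ipc2BOMe, BF3·OEt2; −78 °C; NaOH/H2O2 work-up]. The closed chair transition state should give the anti alcohol (2R,3S)-3-methylpent-4-en-2-ol F10 under reagent control. Cross-metathesis of F10 with vinylboronic acid pinacol ester (Hoveyda–Grubbs II, CH2Cl2, 40 °C) returns to the route at 40, so step 27 is not needed.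

Further compounds
F1 | step 35 | 13-epimer of 50 [(13R,14R)-diol; heptakis-O-TBS macrolactone] | CCCCC[C@H](O[Si](C)(C)C(C)(C)C)[C@H]1C(=O)O[C@H](C)[C@@H](C)/C=C/C=C/C=C/C=C/C=C(/C)[C@H](O[Si](C)(C)C(C)(C)C)[C@H](O)[C@H](O)C[C@@H](O[Si](C)(C)C(C)(C)C)C[C@@H](O[Si](C)(C)C(C)(C)C)C[C@@H](O[Si](C)(C)C(C)(C)C)C[C@H](O[Si](C)(C)C(C)(C)C)C[C@@H]1O[Si](C)(C)C(C)(C)C
F2 | step 35 | 13-O-TES ether of F1 (free C14-OH) | CCCCC[C@H](O[Si](C)(C)C(C)(C)C)[C@H]1C(=O)O[C@H](C)[C@@H](C)/C=C/C=C/C=C/C=C/C=C(/C)[C@H](O[Si](C)(C)C(C)(C)C)[C@H](O)[C@H](O[Si](CC)(CC)CC)C[C@@H](O[Si](C)(C)C(C)(C)C)C[C@@H](O[Si](C)(C)C(C)(C)C)C[C@@H](O[Si](C)(C)C(C)(C)C)C[C@H](O[Si](C)(C)C(C)(C)C)C[C@@H]1O[Si](C)(C)C(C)(C)C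
F3 | step 35 | 13-O-TES 14-O-TBS derivative of F1 | CCCCC[C@H](O[Si](C)(C)C(C)(C)C)[C@H]1C(=O)O[C@H](C)[C@@H](C)/C=C/C=C/C=C/C=C/C=C(/C)[C@H](O[Si](C)(C)C(C)(C)C)[C@H](O[Si](C)(C)C(C)(C)C)[C@H](O[Si](CC)(CC)CC)C[C@@H](O[Si](C)(C)C(C)(C)C)C[C@@H](O[Si](C)(C)C(C)(C)C)C[C@@H](O[Si](C)(C)C(C)(C)C)C[C@H](O[Si](C)(C)C(C)(C)C)C[C@@H]1O[Si](C)(C)C(C)(C)C
F4 | step 35 | 13-epi alcohol, 14-O-TBS (octakis-O-TBS macrolactone, free C13-OH) | CCCCC[C@H](O[Si](C)(C)C(C)(C)C)[C@H]1C(=O)O[C@H](C)[C@@H](C)/C=C/C=C/C=C/C=C/C=C(/C)[C@H](O[Si](C)(C)C(C)(C)C)[C@H](O[Si](C)(C)C(C)(C)C)[C@H](O)C[C@@H](O[Si](C)(C)C(C)(C)C)C[C@@H](O[Si](C)(C)C(C)(C)C)C[C@@H](O[Si](C)(C)C(C)(C)C)C[C@H](O[Si](C)(C)C(C)(C)C)C[C@@H]1O[Si](C)(C)C(C)(C)C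
F5 | step 35 | macrocyclic 13-ketone (octakis-O-TBS) | CCCCC[C@H](O[Si](C)(C)C(C)(C)C)[C@H]1C(=O)O[C@H](C)[C@@H](C)/C=C/C=C/C=C/C=C/C=C(/C)[C@H](O[Si](C)(C)C(C)(C)C)[C@H](O[Si](C)(C)C(C)(C)C)C(=O)C[C@@H](O[Si](C)(C)C(C)(C)C)C[C@@H](O[Si](C)(C)C(C)(C)C)C[C@@H](O[Si](C)(C)C(C)(C)C)C[C@H](O[Si](C)(C)C(C)(C)C)C[C@@H]1O[Si](C)(C)C(C)(C)C
F6 | step 35 | (13S)-alcohol, 14-O-TBS (octakis-O-TBS macrolactone; C13 as in target) | CCCCC[C@H](O[Si](C)(C)C(C)(C)C)[C@H]1C(=O)O[C@H](C)[C@@H](C)/C=C/C=C/C=C/C=C/C=C(/C)[C@H](O[Si](C)(C)C(C)(C)C)[C@H](O[Si](C)(C)C(C)(C)C)[C@@H](O)C[C@@H](O[Si](C)(C)C(C)(C)C)C[C@@H](O[Si](C)(C)C(C)(C)C)C[C@@H](O[Si](C)(C)C(C)(C)C)C[C@H](O[Si](C)(C)C(C)(C)C)C[C@@H]1O[Si](C)(C)C(C)(C)C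
F7 | step 32 | ester of 28 with 40 (C24=C25 alkenyl-Bpin ester) | CCCCC[C@H](O[Si](C)(C)C(C)(C)C)[C@@H](C(=O)O[C@H](C)[C@@H](C)/C=C/B1OC(C)(C)C(C)(C)O1)[C@@H](O[Si](C)(C)C(C)(C)C)C[C@@H](O[Si](C)(C)C(C)(C)C)C[C@H](O[Si](C)(C)C(C)(C)C)C[C@H](O[Si](C)(C)C(C)(C)C)C[C@H](O[Si](C)(C)C(C)(C)C)CCO[Si](CC)(CC)CC
F8 | step 32 | trienal ester (C19 aldehyde) | CCCCC[C@H](O[Si](C)(C)C(C)(C)C)[C@@H](C(=O)O[C@H](C)[C@@H](C)/C=C/C=C/C=C/C=O)[C@@H](O[Si](C)(C)C(C)(C)C)C[C@@H](O[Si](C)(C)C(C)(C)C)C[C@H](O[Si](C)(C)C(C)(C)C)C[C@H](O[Si](C)(C)C(C)(C)C)C[C@H](O[Si](C)(C)C(C)(C)C)CCO[Si](CC)(CC)CC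
F9 | step 32 | tetraenyl-Bpin ester (C18 boronate) | CCCCC[C@H](O[Si](C)(C)C(C)(C)C)[C@@H](C(=O)O[C@H](C)[C@@H](C)/C=C/C=C/C=C/C=C/B1OC(C)(C)C(C)(C)O1)[C@@H](O[Si](C)(C)C(C)(C)C)C[C@@H](O[Si](C)(C)C(C)(C)C)C[C@H](O[Si](C)(C)C(C)(C)C)C[C@H](O[Si](C)(C)C(C)(C)C)C[C@H](O[Si](C)(C)C(C)(C)C)CCO[Si](CC)(CC)CC
F10 | step 26 | (2R,3S)-3-methylpent-4-en-2-ol | O[C@H](C)[C@@H](C)C=C
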